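## Retrosynthetic overview

1. Target ⇒ cut the C2–phenyl bond: enantioselective Pd-catalysed conjugate addition of phenylboronic acid to a 6,8-bis(2-hydroxybenzyl)-5-hydroxy-7-methoxychromone. This attaches ring B and sets C2 in the last step.
2. Chromone ring C ⇒ one-carbon annulation (aminomethylenation, then cyclisation) of the mirror-symmetric 3,5-bis(2-hydroxybenzyl)-2,6-dihydroxy-4-methoxyacetophenone.
3. Both diarylmethane CH2 links ⇒ hydrogenolysis of two benzylic C–O bonds, so the two carbons enter at the aldehyde oxidation level.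
4. Key step: twofold boronic-acid-templated ortho-hydroxyalkylation of 2',6'-dihydroxy-4'-methoxyacetophenone with 2-(benzyloxy)benzaldehyde and PhB(OH)2. Two 1,3,2-dioxaborin rings are fused onto ring A in one operation.
5. Ring order: two temporary dioxaborin rings (step 1) → opened (step 2) → ring C as chromone (step 3) → C2 stereocentre (step 4). Ring A, ring B and the two hydroxyphenyl rings are bought.

Assumption: compounds 1, 2, 3, Bredereck's reagent and (R)-t-BuPyOx are taken as commercially available; compound 5 is used as the mixture of diastereomers at its two benzylic carbons, both of which are removed in step 2.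

## Route

Step 1
Reactants: 1 2',6'-dihydroxy-4'-methoxyacetophenone; 2 2-(benzyloxy)benzaldehyde (2.4 equiv); 3 phenylboronic acid (2.4 equiv)
Product: 5 1-{4,6-bis[2-(benzyloxy)phenyl]-5-methoxy-2,8-diphenyl-4H,6H-benzo[1,2-e:5,4-e']bis([1,3,2]dioxaborinin)-10-yl}ethan-1-one (bis-dioxaborin; diastereomer mixture), via mono-dioxaborin 4 (not isolated)
Conditions: EtCO2H (0.3 equiv), PhMe, reflux, Dean–Stark, 24–36 h
Reagents that add atoms: none
Why: Twofold Nagata ortho-hydroxyalkylation (boronic-acid-templated three-component condensation), in which each phenol forms an aryloxy(phenyl)boron ester that delivers the boron-bound aldehyde to its only free ortho carbon (C3, then C5) through a six-membered transition state and the resulting carbinol is trapped as a cyclic boronate, so two dioxaborin rings form on ring A in one operation with full regiocontrol; the two new benzylic stereocentres form without control and are erased in step 2.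

Step 2
Reactants: 5 bis-dioxaborin
Product: 6 1-[2,6-dihydroxy-3,5-bis(2-hydroxybenzyl)-4-methoxyphenyl]ethan-1-one
Conditions: H2 (1 atm), 10% Pd/C, EtOAc–MeOH (4:1), AcOH (cat.), rt; aqueous work-up
Reagents that add atoms: none
Why: Catalytic hydrogenolysis cleaves the two doubly benzylic C–O bonds of the dioxaborins (after methanolysis of the B–O bonds) and both O-benzyl ethers together, while the chelated aryl methyl ketone and the aryl methyl ether are inert, which removes the two non-target stereocentres and frees all four phenols.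

Step 3
Reactants: 6 1-[2,6-dihydroxy-3,5-bis(2-hydroxybenzyl)-4-methoxyphenyl]ethan-1-one
Product: 8 5-hydroxy-6,8-bis(2-hydroxybenzyl)-7-methoxy-4H-chromen-4-one, via enaminone 7 (not isolated)
Conditions: Bredereck's reagent (4 equiv), PhMe, 80 °C; then conc. HCl, CH2Cl2, rt
Reagents that add atoms: tert-butoxybis(dimethylamino)methane (Bredereck's reagent), CN(C)C(OC(C)(C)C)N(C)C
Why: Enaminone formation at the acetyl methyl group (Bredereck's reagent cannot O-methylate phenols) followed by acid-induced intramolecular oxa-Michael addition and loss of dimethylamine closes ring C as the chromone, and because the two phenols ortho to the ketone are equivalent by symmetry only one chromone can form; no stereocentre is created.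

Step 4
Reactants: 8 5-hydroxy-6,8-bis(2-hydroxybenzyl)-7-methoxy-4H-chromen-4-one; 3 phenylboronic acid (2.5 equiv)
Product: 9 (2S)-5-hydroxy-6,8-bis(2-hydroxybenzyl)-7-methoxy-2-phenyl-2,3-dihydro-4H-chromen-4-one (7-methoxydichamanetin)
Conditions: Pd(OCOCF3)2 (7.5 mol%), (R)-t-BuPyOx [(R)-4-tert-butyl-2-(pyridin-2-yl)-4,5-dihydrooxazole] (9 mol%), NH4PF6 (30 mol%), H2O (5 equiv), ClCH2CH2Cl, 60 °C
Reagents that add atoms: none
Why: Ligand-controlled enantioselective 1,4-addition of an arylboronic acid (Hayashi–Miyaura-type conjugate addition under cationic divalent palladium), in which phenyl is transferred from boron to palladium, adds to one face of the chromone C2=C3 bond and the palladium enolate is protonated by water, so C2 is created directly; the (R)-ligand is chosen because the (S)-ligand gives (R)-3-aryl ketones from cyclic enones and by the same facial model (2R)-flavanones, so the (2S)-configuration results and does not epimerise under the weakly acidic conditions.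

## Compound list

1 | 1-(2,6-dihydroxy-4-methoxyphenyl)ethan-1-one (2',6'-dihydroxy-4'-methoxyacetophenone) | CC(=O)c1c(O)cc(OC)cc1O | starting material
2 | 2-(benzyloxy)benzaldehyde | O=Cc1ccccc1OCc1ccccc1 | starting material
3 | phenylboronic acid | OB(O)c1ccccc1 | starting material
4 | 1-{4-[2-(benzyloxy)phenyl]-7-hydroxy-5-methoxy-2-phenyl-4H-1,3,2-benzodioxaborin-8-yl}ethan-1-one (racemic mono-dioxaborin, not isolated) | CC(=O)c1c(O)cc(OC)c2c1OB(c1ccccc1)OC2c1ccccc1OCc1ccccc1 | intermediate
5 | 1-{4,6-bis[2-(benzyloxy)phenyl]-5-methoxy-2,8-diphenyl-4H,6H-benzo[1,2-e:5,4-e']bis([1,3,2]dioxaborinin)-10-yl}ethan-1-one (ring A with acetyl and OMe on its two free carbons, fused on both sides to a 2-phenyl-4H-1,3,2-dioxaborin ring whose sp3 carbon carries a 2-(benzyloxy)phenyl group; diastereomer mixture) | CC(=O)c1c2OB(c3ccccc3)OC(c3ccccc3OCc3ccccc3)c2c(OC)c2C(c3ccccc3OCc3ccccc3)OB(c3ccccc3)Oc12 | intermediate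
6 | 1-[2,6-dihydroxy-3,5-bis(2-hydroxybenzyl)-4-methoxyphenyl]ethan-1-one | CC(=O)c1c(O)c(Cc2ccccc2O)c(OC)c(Cc2ccccc2O)c1O | intermediate
7 | (E)-1-[2,6-dihydroxy-3,5-bis(2-hydroxybenzyl)-4-methoxyphenyl]-3-(dimethylamino)prop-2-en-1-one (enaminone, not isolated) | CN(C)/C=C/C(=O)c1c(O)c(Cc2ccccc2O)c(OC)c(Cc2ccccc2O)c1O | intermediate
8 | 5-hydroxy-6,8-bis(2-hydroxybenzyl)-7-methoxy-4H-chromen-4-one | COc1c(Cc2ccccc2O)c(O)c2c(c1Cc1ccccc1O)OC=CC2=O | intermediate
9 | (2S)-5-hydroxy-6,8-bis(2-hydroxybenzyl)-7-methoxy-2-phenyl-2,3-dihydro-4H-chromen-4-one (7-methoxydichamanetin) | COc1c(Cc2ccccc2O)c(O)c2c(c1Cc1ccccc1O)O[C@H](c1ccccc1)CC2=O | target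

## Step count and risks

Total step count: 4. Longest linear sequence: 4 steps (1 → 5 → 6 → 8 → 9).

The three steps most likely to fail are steps 1, 4 and 3.

**Step 1 (twofold Nagata annulation).** The acetyl-chelated phenols may esterify boron poorly, the second annulation builds a hexasubstituted ring, and an ionised dioxaborin can alkylate a not-yet-substituted ring to give triarylmethane dimers. The fallback sets out from 1 and comes back to the route at 8; it builds ring C first and then installs both benzyl groups at the alcohol oxidation level. Compound 1 is heated with Bredereck's reagent to give (E)-3-(dimethylamino)-1-(2,6-dihydroxy-4-methoxyphenyl)prop-2-en-1-one F1, which is closed with HCl in CH2Cl2 to 5-hydroxy-7-methoxy-4H-chromen-4-one F2. F2 is then alkylated twice, at C6 and C8, with 2-hydroxybenzyl alcohol (3 equiv) and ZnCl2 in dioxane at 90 °C, a Friedel–Crafts alkylation through the ortho-quinone methide, to give 8.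

**Step 4 (asymmetric conjugate addition).** The chromone is electron-rich, carries a chelating 5-OH and two free phenols that can bind palladium, and may react slowly or with low enantiomeric excess. The fallback sets out from 6 and comes back at 9; it gives up catalytic enantiocontrol for a racemic closure and a resolution with recycling. Compound 6 is condensed with benzaldehyde (KOH, EtOH–H2O, rt, Claisen–Schmidt) to give (E)-1-[2,6-dihydroxy-3,5-bis(2-hydroxybenzyl)-4-methoxyphenyl]-3-phenylprop-2-en-1-one F3. F3 cyclises by oxa-Michael addition (NaOAc, EtOH, reflux) to racemic 5-hydroxy-6,8-bis(2-hydroxybenzyl)-7-methoxy-2-phenyl-2,3-dihydro-4H-chromen-4-one F4. Preparative chromatography on an amylose tris(3,5-dimethylphenylcarbamate) phase separates 9 from (2R)-5-hydroxy-6,8-bis(2-hydroxybenzyl)-7-methoxy-2-phenyl-2,3-dihydro-4H-chromen-4-one F5. F5 is re-racemised with NaOAc in hot EtOH through ring opening to F3 and is recycled.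

**Step 3 (chromone formation on a tetraphenol).** Four acidic phenols can consume the aminomethylenating reagent and suppress enolisation of the hindered acetyl group. The fallback sets out from 5 and comes back at 8; it keeps the two remote phenols as benzyl ethers through the annulation. Compound 5 is treated with Et3SiH (2.5 equiv) and CF3CO2H in CH2Cl2 at 0 °C, an ionic hydrogenation that reduces only the two dioxaborin C–O bonds, to give 1-{3,5-bis[2-(benzyloxy)benzyl]-2,6-dihydroxy-4-methoxyphenyl}ethan-1-one F6. Bredereck's reagent converts F6 into (E)-1-{3,5-bis[2-(benzyloxy)benzyl]-2,6-dihydroxy-4-methoxyphenyl}-3-(dimethylamino)prop-2-en-1-one F7, which is closed with HCl to 6,8-bis[2-(benzyloxy)benzyl]-5-hydroxy-7-methoxy-4H-chromen-4-one F8. The benzyl ethers are then removed with BCl3 and pentamethylbenzene in CH2Cl2 at −78 °C, which leaves the chromone double bond and the 7-OMe group untouched, to give 8.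

## Further compounds

F1 | step 1 | (E)-3-(dimethylamino)-1-(2,6-dihydroxy-4-methoxyphenyl)prop-2-en-1-one | CN(C)/C=C/C(=O)c1c(O)cc(OC)cc1O
F2 | step 1 | 5-hydroxy-7-methoxy-4H-chromen-4-one | COc1cc(O)c2c(c1)OC=CC2=O
F3 | step 4 | (E)-1-[2,6-dihydroxy-3,5-bis(2-hydroxybenzyl)-4-methoxyphenyl]-3-phenylprop-2-en-1-one | O=C(/C=C/c1ccccc1)c1c(O)c(Cc2ccccc2O)c(OC)c(Cc2ccccc2O)c1O
F4 | step 4 | racemic 5-hydroxy-6,8-bis(2-hydroxybenzyl)-7-methoxy-2-phenyl-2,3-dihydro-4H-chromen-4-one | COc1c(Cc2ccccc2O)c(O)c2c(c1Cc1ccccc1O)OC(c1ccccc1)CC2=O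
F5 | step 4 | (2R)-5-hydroxy-6,8-bis(2-hydroxybenzyl)-7-methoxy-2-phenyl-2,3-dihydro-4H-chromen-4-one | COc1c(Cc2ccccc2O)c(O)c2c(c1Cc1ccccc1O)O[C@@H](c1ccccc1)CC2=O
F6 | step 3 | 1-{3,5-bis[2-(benzyloxy)benzyl]-2,6-dihydroxy-4-methoxyphenyl}ethan-1-one | CC(=O)c1c(O)c(Cc2ccccc2OCc2ccccc2)c(OC)c(Cc2ccccc2OCc2ccccc2)c1O
F7 | step 3 | (E)-1-{3,5-bis[2-(benzyloxy)benzyl]-2,6-dihydroxy-4-methoxyphenyl}-3-(dimethylamino)prop-2-en-1-one | CN(C)/C=C/C(=O)c1c(O)c(Cc2ccccc2OCc2ccccc2)c(OC)c(Cc2ccccc2OCc2ccccc2)c1O
F8 | step 3 | 6,8-bis[2-(benzyloxy)benzyl]-5-hydroxy-7-methoxy-4H-chromen-4-one | COc1c(Cc2ccccc2OCc2ccccc2)c(O)c2c(c1Cc1ccccc1OCc1ccccc1)OC=CC2=O
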